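**Plan**

1. The retrosynthesis first cuts the aryl ester C–O bond between the ring A carbonyl and the C4 oxygen of ring B; ring B traces back to olivetolic acid, whose arene is bought.
2. Ring A is then cut at C5–C6, C3–C4 and C1–C6 into an ester-bearing α'-diazo enone and methoxyethyne. Ring A is a 1,2,3,5-tetrasubstituted benzene with the carboxyl carbon at C1, heptyl at C2 and meta oxygens at C4 and C6, which is the pattern a vinylketene and an alkoxyalkyne lay down.
3. Forward: decan-2-one and glyoxylic acid give an E keto enoic acid, then its benzyl ester and the diazoketone; the photochemical benzannulation closes ring A, the only ring the route makes.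
4. Ring A is O-methylated and debenzylated, joined to the 4-OH of benzyl olivetolate, the chelated 2-OH of ring B is methylated, and the benzyl ester is removed last.
5. The target has no stereocenter; the only stereochemical element on the way is the E alkene of the diazoketone, set under thermodynamic control in the aldol condensation.

Key step: step 5

Assumption: olivetolic acid is taken as purchased, and methoxyethyne is made fresh because it is too volatile and unstable to store.

**Route**

Step 1
Reactants: 1 chloroacetaldehyde dimethyl acetal (2-chloro-1,1-dimethoxyethane)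
Product: 3 methoxyethyne, via sodium methoxyethynide 2 (not isolated)
Conditions: NaNH2 (3 equiv), liq. NH3, −33 °C; evaporate NH3; cold sat. aq. NH4Cl, −20 °C to rt; distil into ClCH2CH2Cl at −20 °C
Reagents that add atoms: none
Why: Double elimination with NaNH2 in liquid NH3, the standard preparation of 1-alkoxyalkynes from haloacetals, removes methanol and then HCl, holds the ynol ether as its sodium acetylide until the NH4Cl quench, and lets the low-boiling product be distilled straight into the solvent of step 5.

Step 2
Reactants: 4 decan-2-one; 5 glyoxylic acid (used as the commercial monohydrate)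
Product: 6 (E)-3-acetyldec-2-enoic acid
Conditions: 85% H3PO4, 80 °C
Reagents that add atoms: none
Why: In this acid-catalysed aldol condensation the more substituted enol of the methyl ketone (toward C3) adds to glyoxylic acid, and dehydration should give the open-chain E acid with acetyl and carboxyl trans, the thermodynamically favoured geometry and the one the later electrocyclization needs.

Step 3
Reactants: 6 (E)-3-acetyldec-2-enoic acid
Product: 7 benzyl (E)-3-acetyldec-2-enoate
Conditions: BnBr, KHCO3, DMF, rt
Reagents that add atoms: benzyl bromide, BrCc1ccccc1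
Why: SN2 O-alkylation of the carboxylate with a weak base should leave the electrophilic enone and the alkene geometry untouched.

Step 4
Reactants: 7 benzyl (E)-3-acetyldec-2-enoate
Product: 9 benzyl (E)-3-(2-diazoacetyl)dec-2-enoate, via trifluoroacetyl diketone 8 (not isolated)
Conditions: LiN(SiMe3)2, THF, −78 °C; CF3CO2CH2CF3; then MsN3, Et3N, H2O, MeCN, rt
Reagents that add atoms: methanesulfonyl azide, CS(=O)(=O)N=[N+]=[N-]
Why: In this detrifluoroacetylative diazo transfer (a Regitz-type transfer through an activating acyl group) the kinetic lithium enolate of the methyl ketone is trifluoroacetylated and the activated 1,3-diketone 8 passes its methylene to the sulfonyl azide with loss of the trifluoroacetyl group, the sequence made for α,β-unsaturated ketones whose acid chlorides would undergo dipolar cycloaddition with diazomethane.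

Step 5
Reactants: 9 benzyl (E)-3-(2-diazoacetyl)dec-2-enoate; 3 methoxyethyne
Product: 14 benzyl 2-heptyl-6-hydroxy-4-methoxybenzoate, via vinylketene 10 (not isolated), via cyclobutenone 11 (not isolated), via dienylketene 12 (not isolated), via cyclohexadienone 13 (not isolated)
Conditions: 3 (3 equiv), hν (254 nm, low-pressure Hg lamp, sealed Vycor tube), degassed ClCH2CH2Cl, 10–20 °C; then 80 °C
Reagents that add atoms: none
Why: Light expels N2 from 9 and the alkenyl group shifts to the diazo carbon (photochemical Wolff rearrangement) to give vinylketene 10, whose electrophilic ketene carbon is attacked by the CH carbon of the ynol ether in a 2+2 cycloaddition that forms C5-C6 and C3-C4 and gives the 4-alkenyl-3-methoxycyclobutenone 11. Four-electron electrocyclic opening of 11 (by light or in the 80 °C stage) gives dienylketene 12, ring A then closes by a thermal disrotatory six-electron electrocyclization between the ketene carbon and the ester-bearing alkene carbon (C1-C6), and the β-keto ester 13 should enolise at once to the aromatic phenol 14. The closest known reaction type is the Danheiser benzannulation in its diazoketone form, in which α,β-unsaturated α'-diazo ketones and alkoxyalkynes give resorcinol monoethers; the benzyl ester on the alkene terminus is carried through as a spectator. No stereocenter survives, since the sp3 carbons of 11 and 13 form racemic and are erased on aromatization. The step needs one regiochemical outcome in the cycloaddition, and the polarity of the ynol ether (nucleophilic at CH, oxygen-stabilised positive charge at C-OMe) secures it, so that the methoxy group ends at C4, meta to the new hydroxyl. The E alkene of 9 keeps the ester remote from the ketene, which shuts off oxa-electrocyclization to a pyranone and puts hydrogen instead of the ester inside at the closing terminus, and because cyclobutenone opening is reversible the heating stage should funnel wrongly opened material to 14.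

Step 6
Reactants: 14 benzyl 2-heptyl-6-hydroxy-4-methoxybenzoate
Product: 15 benzyl 2-heptyl-4,6-dimethoxybenzoate
Conditions: MeI, K2CO3, acetone, reflux
Reagents that add atoms: iodomethane, CI
Why: Williamson ether synthesis on the chelated salicylate-type phenol, under conditions to which the benzyl ester is inert.

Step 7
Reactants: 15 benzyl 2-heptyl-4,6-dimethoxybenzoate
Product: 16 2-heptyl-4,6-dimethoxybenzoic acid
Conditions: H2 (1 atm), Pd/C, EtOAc, rt
Reagents that add atoms: none
Why: Hydrogenolysis of the benzyl ester frees the doubly ortho-substituted acid under neutral conditions, where saponification of so hindered an ester would be sluggish.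

Step 8
Reactants: 17 olivetolic acid (2,4-dihydroxy-6-pentylbenzoic acid)
Product: 18 benzyl 2,4-dihydroxy-6-pentylbenzoate
Conditions: BnBr, KHCO3, DMF, rt
Reagents that add atoms: benzyl bromide, BrCc1ccccc1
Why: Hydrogencarbonate ionises only the carboxylic acid, so SN2 benzylation should give the ester and leave both phenols free, and room temperature avoids decarboxylation of the resorcylic acid.

Step 9
Reactants: 16 2-heptyl-4,6-dimethoxybenzoic acid; 18 benzyl 2,4-dihydroxy-6-pentylbenzoate
Product: 20 benzyl 4-[(2-heptyl-4,6-dimethoxybenzoyl)oxy]-2-hydroxy-6-pentylbenzoate, via mixed trifluoroacetic anhydride 19 (not isolated)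
Conditions: (CF3CO)2O, toluene, 0 °C to rt
Reagents that add atoms: none
Why: In this mixed-anhydride esterification, the classical depside coupling, the electron-rich hindered acid forms the acylium-like donor 19, which should acylate the free 4-OH only, because the 2-OH is hydrogen-bonded to the neighbouring ester carbonyl and far less nucleophilic.

Step 10
Reactants: 20 benzyl 4-[(2-heptyl-4,6-dimethoxybenzoyl)oxy]-2-hydroxy-6-pentylbenzoate
Product: 21 benzyl 4-[(2-heptyl-4,6-dimethoxybenzoyl)oxy]-2-methoxy-6-pentylbenzoate
Conditions: MeI, K2CO3, acetone, reflux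
Reagents that add atoms: iodomethane, CI
Why: Williamson methylation of the one remaining phenol, with the depside carbonyl shielded from acyl transfer by its two ortho substituents and no nucleophile stronger than carbonate present.

Step 11
Reactants: 21 benzyl 4-[(2-heptyl-4,6-dimethoxybenzoyl)oxy]-2-methoxy-6-pentylbenzoate
Product: 22 4-[(2-heptyl-4,6-dimethoxybenzoyl)oxy]-2-methoxy-6-pentylbenzoic acid (target)
Conditions: H2 (1 atm), Pd/C, EtOAc, rt
Reagents that add atoms: none
Why: Neutral hydrogenolysis of the benzyl ester should leave the aryl ester link and the three methyl ethers intact and give the free acid of ring B.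

**Compound list**

1 | chloroacetaldehyde dimethyl acetal (2-chloro-1,1-dimethoxyethane) | COC(CCl)OC | starting material
2 | sodium methoxyethynide | [Na+].[C-]#COC | intermediate
3 | methoxyethyne | C#COC | intermediate
4 | decan-2-one | CCCCCCCCC(C)=O | starting material
5 | glyoxylic acid (used as the commercial monohydrate) | O=CC(=O)O | starting material
6 | (E)-3-acetyldec-2-enoic acid | CCCCCCC/C(C(C)=O)=C\C(=O)O | intermediate
7 | benzyl (E)-3-acetyldec-2-enoate | CCCCCCC/C(C(C)=O)=C\C(=O)OCc1ccccc1 | intermediate
8 | benzyl (E)-3-(4,4,4-trifluoro-3-oxobutanoyl)dec-2-enoate | CCCCCCC/C(C(=O)CC(=O)C(F)(F)F)=C\C(=O)OCc1ccccc1 | intermediate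
9 | benzyl (E)-3-(2-diazoacetyl)dec-2-enoate | CCCCCCC/C(C(=O)C=[N+]=[N-])=C\C(=O)OCc1ccccc1 | intermediate
10 | benzyl (E)-3-(2-oxoethenyl)dec-2-enoate (vinylketene) | CCCCCCC/C(C=C=O)=C\C(=O)OCc1ccccc1 | intermediate
11 | benzyl (E)-3-(2-methoxy-4-oxocyclobut-2-en-1-yl)dec-2-enoate (racemic) | CCCCCCC/C(C1C(OC)=CC1=O)=C\C(=O)OCc1ccccc1 | intermediate
12 | benzyl (2E,4E)-3-heptyl-5-methoxy-7-oxohepta-2,4,6-trienoate (dienylketene) | O=C=C/C(OC)=C\C(CCCCCCC)=C\C(=O)OCc1ccccc1 | intermediate
13 | benzyl 2-heptyl-4-methoxy-6-oxocyclohexa-2,4-diene-1-carboxylate (racemic) | CCCCCCCC1=CC(OC)=CC(=O)C1C(=O)OCc1ccccc1 | intermediate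
14 | benzyl 2-heptyl-6-hydroxy-4-methoxybenzoate | CCCCCCCc1cc(OC)cc(O)c1C(=O)OCc1ccccc1 | intermediate
15 | benzyl 2-heptyl-4,6-dimethoxybenzoate | CCCCCCCc1cc(OC)cc(OC)c1C(=O)OCc1ccccc1 | intermediate
16 | 2-heptyl-4,6-dimethoxybenzoic acid | CCCCCCCc1cc(OC)cc(OC)c1C(=O)O | intermediate
17 | olivetolic acid (2,4-dihydroxy-6-pentylbenzoic acid) | CCCCCc1cc(O)cc(O)c1C(=O)O | starting material
18 | benzyl 2,4-dihydroxy-6-pentylbenzoate | CCCCCc1cc(O)cc(O)c1C(=O)OCc1ccccc1 | intermediate
19 | 2-heptyl-4,6-dimethoxybenzoic trifluoroacetic anhydride | CCCCCCCc1cc(OC)cc(OC)c1C(=O)OC(=O)C(F)(F)F | intermediate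
20 | benzyl 4-[(2-heptyl-4,6-dimethoxybenzoyl)oxy]-2-hydroxy-6-pentylbenzoate | CCCCCCCc1cc(OC)cc(OC)c1C(=O)Oc1cc(CCCCC)c(C(=O)OCc2ccccc2)c(O)c1 | intermediate
21 | benzyl 4-[(2-heptyl-4,6-dimethoxybenzoyl)oxy]-2-methoxy-6-pentylbenzoate | CCCCCCCc1cc(OC)cc(OC)c1C(=O)Oc1cc(CCCCC)c(C(=O)OCc2ccccc2)c(OC)c1 | intermediate
22 | 4-[(2-heptyl-4,6-dimethoxybenzoyl)oxy]-2-methoxy-6-pentylbenzoic acid | CCCCCCCc1cc(OC)cc(OC)c1C(=O)Oc1cc(CCCCC)c(C(=O)O)c(OC)c1 | target

**Step count**

Total step count: 11.
Longest linear sequence: 9 steps (steps 2, 3, 4, 5, 6, 7, 9, 10 and 11, from decan-2-one). Step 1 and step 8 are one-step branches that join at steps 5 and 9.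

**Steps most likely to fail**

1. Step 5. The enoate of 9 or 10 may photoisomerise to the Z geometry, after which the ketene can close onto the ester carbonyl to give a pyranone instead of the carbocycle. The diazo group may also add as a dipole to the doubly activated alkene before photolysis, and the ester-substituted ketene may oligomerise faster than it traps the ynol ether. The fallback runs the benzannulation in its established alkyl-only form and brings the carboxyl carbon in afterwards; it sets out from 4 and returns at 16.
   - Decan-2-one 4 is α-methylenated at C3 ((CH2O)n, i-Pr2NH·CF3CO2H, THF, reflux) to 3-methylidenedecan-2-one F1.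
   - Trifluoroacetylation of its lithium enolate (LiN(SiMe3)2, CF3CO2CH2CF3) gives 1,1,1-trifluoro-5-methylidenedodecane-2,4-dione F2, and diazo transfer (MsN3, Et3N) gives 1-diazo-3-methylidenedecan-2-one F3.
   - Irradiation of F3 with 3 under the conditions of step 5 should pass through 3-methylidenedec-1-en-1-one F4, 3-methoxy-4-(non-1-en-2-yl)cyclobut-2-en-1-one F5, (3E)-3-methoxy-5-methylidenedodeca-1,3-dien-1-one F6 and 5-heptyl-3-methoxycyclohexa-2,4-dien-1-one F7 to 3-heptyl-5-methoxyphenol F8.
   - Methylation (MeI, K2CO3, acetone) gives 1-heptyl-3,5-dimethoxybenzene F9.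
   - Vilsmeier–Haack formylation (POCl3, DMF) at the position flanked by heptyl and methoxy gives 2-heptyl-4,6-dimethoxybenzaldehyde F10.
   - Pinnick oxidation (NaClO2, NaH2PO4, 2-methylbut-2-ene, t-BuOH/H2O) gives acid 16, and the route resumes with step 9.

2. Step 4. The lithium enolate may add to the doubly activated alkene of a second molecule (Michael oligomerisation), or the base may deprotonate the allylic C4 position instead of the methyl group. The fallback replaces the hard enolate by soft enolisation and electrophilic acylation; it sets out from 7 and returns at 8.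
   - Me3SiOSO2CF3 and Et3N (CH2Cl2, 0 °C) convert 7 into benzyl (E)-3-{1-[(trimethylsilyl)oxy]ethenyl}dec-2-enoate F11.
   - C-Trifluoroacetylation of F11 with (CF3CO)2O (CH2Cl2, 0 °C) gives diketone 8 without any strong base.
   - 8 is then taken through the same MsN3/Et3N diazo transfer to 9.

3. Step 10. Slow alkylation of the chelated phenol may let base-induced acyl transfer or cleavage of the depside link compete, or leave the methylation incomplete. The fallback methylates ring B before the coupling; it sets out from 18 and returns at 21.
   - Selective silylation of the unchelated 4-OH of 18 (i-Pr3SiCl, imidazole, DMF) gives benzyl 2-hydroxy-6-pentyl-4-[(triisopropylsilyl)oxy]benzoate F12.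
   - Methylation (MeI, K2CO3, acetone, reflux) gives benzyl 2-methoxy-6-pentyl-4-[(triisopropylsilyl)oxy]benzoate F13.
   - Desilylation (Bu4NF, AcOH, THF, 0 °C) gives benzyl 4-hydroxy-2-methoxy-6-pentylbenzoate F14.
   - F14 is coupled with acid 16 under the conditions of step 9 (through 19) to give 21 directly, and the route ends with step 11.

**Further compounds**

F1 | step 5 | 3-methylidenedecan-2-one | CCCCCCCC(=C)C(C)=O
F2 | step 5 | 1,1,1-trifluoro-5-methylidenedodecane-2,4-dione | CCCCCCCC(=C)C(=O)CC(=O)C(F)(F)F
F3 | step 5 | 1-diazo-3-methylidenedecan-2-one | CCCCCCCC(=C)C(=O)C=[N+]=[N-]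
F4 | step 5 | 3-methylidenedec-1-en-1-one | CCCCCCCC(=C)C=C=O
F5 | step 5 | 3-methoxy-4-(non-1-en-2-yl)cyclobut-2-en-1-one (racemic) | CCCCCCCC(=C)C1C(OC)=CC1=O
F6 | step 5 | (3E)-3-methoxy-5-methylidenedodeca-1,3-dien-1-one | O=C=C/C(OC)=C\C(=C)CCCCCCC
F7 | step 5 | 5-heptyl-3-methoxycyclohexa-2,4-dien-1-one | CCCCCCCC1=CC(OC)=CC(=O)C1
F8 | step 5 | 3-heptyl-5-methoxyphenol | CCCCCCCc1cc(O)cc(OC)c1
F9 | step 5 | 1-heptyl-3,5-dimethoxybenzene | CCCCCCCc1cc(OC)cc(OC)c1
F10 | step 5 | 2-heptyl-4,6-dimethoxybenzaldehyde | CCCCCCCc1cc(OC)cc(OC)c1C=O
F11 | step 4 | benzyl (E)-3-{1-[(trimethylsilyl)oxy]ethenyl}dec-2-enoate | CCCCCCC/C(C(=C)O[Si](C)(C)C)=C\C(=O)OCc1ccccc1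
F12 | step 10 | benzyl 2-hydroxy-6-pentyl-4-[(triisopropylsilyl)oxy]benzoate | CCCCCc1cc(O[Si](C(C)C)(C(C)C)C(C)C)cc(O)c1C(=O)OCc1ccccc1
F13 | step 10 | benzyl 2-methoxy-6-pentyl-4-[(triisopropylsilyl)oxy]benzoate | CCCCCc1cc(O[Si](C(C)C)(C(C)C)C(C)C)cc(OC)c1C(=O)OCc1ccccc1
F14 | step 10 | benzyl 4-hydroxy-2-methoxy-6-pentylbenzoate | CCCCCc1cc(O)cc(OC)c1C(=O)OCc1ccccc1
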